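A direct plan would build the hydrindenedione A1 by an amino acid-mediated aldol annulation, set C9 by reductive hydroxymethylation of the enone to the keto alcohol A2, carry ring B to the allylic alcohol A3 while C11 waits as a silyl ether, enlarge the five-membered ring to the decalin enol triflate A4 and close with a Heck coupling of the vinyl compound A5 to attach the butenolide.
Its weakest steps would be:
- the one-carbon ring enlargement of A3 to A4 through a β-oxido carbenoid: ring A would first be made with the wrong size, and the correction would need a bulky carbenoid to add to an enolisable ketone next to a quaternary carbon and the right bond to migrate, late and on a dianion;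
- the hydroxymethylation that gives A2: facial control on the reduction enolate is uncertain, the β-hydroxy ketone is prone to retro-aldol cleavage, and the CH2OH group would then cost protection, deprotection, oxidation and methylenation only to become a vinyl group;
- the final Heck coupling of A5: a neopentyl vinyl group would have to react with a base-labile 4-halobutenolide in hot amine on the complete diacetate, so the most valuable material would be at risk in the last step.

**Retrosynthetic overview**
The new route would cut the decalin at C5–C10 and C8–C9 and form both bonds, together with C19–H, in one reductive Michael–aldol bicyclisation of an acyclic enone–enal–ketone: ring A closes first (C5–C10), ring B second (C8–C9).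
C6 and C7 would be bought as D-tartaric acid (as its acetonide, the only protecting group of the route); C5, C10, C9 and C8, that is both quaternary carbons and the tertiary carbinol, would be relayed from them in that single event.
The hydride that starts the cascade becomes the C19 methyl group, the C4 ketone that anchors the enolate later gives the C3=C4–CH3 unit through its enol triflate, and the aldol aldehyde is C11, extended by iodo-olefination and Stille coupling with a stannyl butenolide.
Thus no ring is made with the wrong size, C9 is closed into ring B instead of being alkylated, no C11 protecting group is carried, and the butenolide is attached by a mild coupling three steps before the end.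

Key step: step 8

Remark: clerodane numbering of the target is used for all compounds (C18 on C4, C19 on C5, C17 on C8, C20 and C11 on C9); β is the face of the C19 methyl group, α the opposite face.

Step 1
Reactants: 1 dimethyl (4S,5S)-2,2-dimethyl-1,3-dioxolane-4,5-dicarboxylate
Product: 2 bis(N-methoxy-N-methylamide) of the D-tartrate acetonide
Conditions: MeNH(OMe)·HCl (5 equiv), i-PrMgCl (10 equiv), THF, −20 → 0 °C
Reagents that add atoms: N,O-dimethylhydroxylamine hydrochloride CNOC.Cl
Why: Aminolysis of both esters by the chloromagnesium amide gives the bis(N-methoxy-N-methylamide); the two stereocentres are not enolised at low temperature.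

Step 2
Reactants: 2 bis(N-methoxy-N-methylamide) of the D-tartrate acetonide
Product: 3 C2-symmetric diketone (4S,5S)-4,5-diacetyl-2,2-dimethyl-1,3-dioxolane
Conditions: MeMgBr (2.5 equiv), THF, −10 → 0 °C; aq NH4Cl
Reagents that add atoms: methylmagnesium bromide C[Mg]Br
Why: Grignard addition to the N-methoxy-N-methylamides stops at the ketone because the chelated tetrahedral adducts survive until work-up.

Step 3
Reactants: 3 C2-symmetric diketone
Product: 4 mono enol triflate (C5=C19H2 with C5–OTf)
Conditions: KN(SiMe3)2 (1.0 equiv), THF, −78 °C; PhNTf2 (1.05 equiv), −78 → 0 °C; recovered 3 would be recycled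
Reagents that add atoms: N-phenylbis(trifluoromethanesulfonimide) O=S(=O)(N(c1ccccc1)S(=O)(=O)C(F)(F)F)C(F)(F)F
Why: Kinetic deprotonation of one methyl ketone at its CH3 group and O-sulfonylation of the enolate (enol triflate formation); because 3 is C2-symmetric either carbonyl gives the same monotriflate, and one equivalent of base limits double reaction.

Step 4
Reactants: 4 mono enol triflate
Product: 5 vinylstannane (C5–SnMe3)
Conditions: Me3SnSnMe3 (1.2 equiv), Pd(PPh3)4 (5 mol %), LiCl (6 equiv), THF, 65 °C
Reagents that add atoms: hexamethylditin C[Sn](C)(C)[Sn](C)(C)C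
Why: Palladium-catalysed stannylation of the enol triflate (Stille-type coupling with a distannane) turns C5 into a vinyl nucleophile and leaves the methyl ketone untouched.

Step 5
Reactants: 6 hex-5-enoic acid
Product: 7 S-phenyl hex-5-enethioate
Conditions: PhSH (1.1 equiv), N,N'-dicyclohexylcarbodiimide (1.1 equiv), 4-(dimethylamino)pyridine (5 mol %), CH2Cl2, 0 °C → rt
Reagents that add atoms: thiophenol Sc1ccccc1
Why: Carbodiimide-mediated thioesterification of the acid.

Step 6
Reactants: 7 S-phenyl hex-5-enethioate; 8 methacrolein
Product: 9 S-phenyl (5E)-6-methyl-7-oxohept-5-enethioate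
Conditions: 8 (5 equiv), second-generation Hoveyda–Grubbs catalyst RuCl2(H2IMes)(=CH-C6H4-2-O-i-Pr) (3 mol %), CH2Cl2, 40 °C
Reagents that add atoms: none
Why: Olefin cross-metathesis of the terminal alkene with excess methacrolein; the trisubstituted enal forms as the thermodynamically preferred E isomer.

Step 7
Reactants: 5 vinylstannane; 9 S-phenyl (5E)-6-methyl-7-oxohept-5-enethioate
Product: 10 acyclic enone–enal–ketone (α-methylene ketone at C4/C5; E-enal at C10=C9–C11; methyl ketone at C8)
Conditions: Pd2(dba)3 (2.5 mol %), P(2-furyl)3 (10 mol %), copper diphenylphosphinate CuO2PPh2 (1.3 equiv), THF, rt → 40 °C; used at once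
Reagents that add atoms: none
Why: Liebeskind–Srogl coupling of the thioester with the vinylstannane forms the C4–C5 bond and the α-methylene ketone under neutral conditions that spare the enal, the methyl ketone and the α-alkoxy stereocentres.

Step 8
Reactants: 10 acyclic enone–enal–ketone
Product: 13 trans-decalin keto aldol (4-oxo; 6β,7α-acetonide; 8α-OH; 9α-CHO), via copper enolate 11 (not isolated), via ring A aldehyde enolate 12 (not isolated)
Conditions: [(Ph3P)CuH]6 (0.19 equiv, 1.1 equiv of hydride), toluene, −40 → 0 °C; aq NH4Cl
Reagents that add atoms: none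
Why: Proposed new method: [(Ph3P)CuH]6 delivers hydride to the unsubstituted terminal carbon C19 of the α-methylene ketone and gives the copper enolate 11 regiospecifically, 11 adds through C5 to C10 of the enal (Michael addition) and the resulting aldehyde enolate 12 adds through C9 to the C8 ketone (aldol addition), so that C19–H, C5–C10 and C8–C9 are formed in one flask. The closest known reaction types are the copper hydride- and cobalt hydride-mediated reductive aldol cyclisations and reductive Michael cyclisations of enones, each of which closes one ring; their union in one substrate with formation of a quaternary carbon is the new element. Ring A closes in a 6-(enolendo)-exo-trig Michael mode and ring B in a 6-(enolexo)-exo-trig aldol mode, both through chair-like transition states. C5 is set by C6, because the enolate oxygen and the dioxolane oxygen O6 are held syn on copper (the chelate known from the alkylation of β-alkoxy enolates), C7 covers one face and C10 adds to the other, while C10 is set by the equatorial position of the enal chain in the chair, which places C6 and C9 trans and gives the trans-decalin. C9 is set by allylic 1,3-strain, which keeps C10–H in the plane of the Z enolate of 12 so that C8 bonds to the face that leaves C20 axial and the formyl group equatorial, and C8 is set by the equatorial position of its methyl group C17 in the closed chair-like aldol transition state, which leaves the 8-hydroxyl axial and cis to the formyl group. The step needs hydride attack on the enone before the enal and the ketone, which the unhindered terminal CH2 of the enone against a β-substituted, α-branched enal and the inertness of the reagent to isolated carbonyl groups should secure, and it needs both ring closures to outrun protonation, which the aprotic medium and the gauche arrangement of C5 and C8 on the trans-acetonide favour.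

Step 9
Reactants: 13 trans-decalin keto aldol
Product: 14 E-vinyl iodide (C11=C12–I)
Conditions: CrCl2 (8 equiv), CHI3 (3 equiv), THF/1,4-dioxane (1:6), 0 °C → rt
Reagents that add atoms: iodoform IC(I)I
Why: Takai olefination converts the non-enolisable neopentyl aldehyde into the E-vinyl iodide under non-basic conditions that avoid retro-aldol cleavage; the hindered C4 ketone should not react.

Step 10
Reactants: 14 E-vinyl iodide
Product: 15 Δ3 enol triflate (C4–OTf)
Conditions: KN(SiMe3)2 (2.2 equiv), THF, −78 °C; PhNTf2 (1.2 equiv), −78 → −20 °C
Reagents that add atoms: N-phenylbis(trifluoromethanesulfonimide) O=S(=O)(N(c1ccccc1)S(=O)(=O)C(F)(F)F)C(F)(F)F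
Why: Deprotonation of the tertiary hydroxyl and of C3, the only enolisable position of the C4 ketone because C5 is quaternary, followed by O-sulfonylation of the enolate gives the Δ3 enol triflate regiospecifically; the hindered tertiary alkoxide should not be sulfonylated.

Step 11
Reactants: 16 4-bromofuran-2(5H)-one
Product: 17 4-(tributylstannyl)furan-2(5H)-one
Conditions: Bu3SnSnBu3 (1.1 equiv), Pd(PPh3)4 (3 mol %), toluene, 100 °C
Reagents that add atoms: hexabutylditin CCCC[Sn](CCCC)(CCCC)[Sn](CCCC)(CCCC)CCCC
Why: Palladium-catalysed stannylation of the vinylogous acyl bromide gives the butenolide as a neutral coupling partner.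

Step 12
Reactants: 15 Δ3 enol triflate; 17 4-(tributylstannyl)furan-2(5H)-one
Product: 18 11E-dienyl butenolide with the C4 enol triflate
Conditions: Pd2(dba)3 (5 mol %), AsPh3 (20 mol %), CuI (10 mol %), DMF, rt
Reagents that add atoms: none
Why: Stille coupling; oxidative addition into the C–I bond is much faster than into the hindered enol triflate next to the quaternary C5 at room temperature without added chloride, and the coupling retains the E geometry of C11=C12.

Step 13
Reactants: 18 11E-dienyl butenolide with the C4 enol triflate
Product: 19 Δ3-4-methyl compound (6β,7α-acetonide of the triol)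
Conditions: Me2Zn (3 equiv), PdCl2(dppf) (5 mol %), THF, 0 → 50 °C
Reagents that add atoms: dimethylzinc C[Zn]C
Why: Negishi coupling of the enol triflate installs the C18 methyl group and fixes the C3=C4 double bond; the organozinc reagent does not add to the butenolide.

Step 14
Reactants: 19 Δ3-4-methyl compound
Product: 20 6β,7α,8α-triol
Conditions: AcOH/H2O (4:1), 45 °C
Reagents that add atoms: none
Why: Acid-catalysed hydrolysis of the strained trans-fused acetonide under conditions too mild to ionise the tertiary alcohol or move the ring A alkene.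

Step 15
Reactants: 20 6β,7α,8α-triol
Product: 21 target, 6β,7α-diacetoxy-8α-hydroxycleroda-3,11E,13-trien-15,16-olide
Conditions: Ac2O (4 equiv), pyridine, 4-(dimethylamino)pyridine (0.1 equiv), CH2Cl2, rt
Reagents that add atoms: acetic anhydride CC(=O)OC(C)=O
Why: Acylation of the two equatorial secondary hydroxyls under nucleophilic catalysis; the hindered axial tertiary 8-hydroxyl should not react at room temperature.

**Compound list**

1 | dimethyl (4S,5S)-2,2-dimethyl-1,3-dioxolane-4,5-dicarboxylate (acetonide of dimethyl D-tartrate) | CC1(C)O[C@H](C(=O)OC)[C@H](O1)C(=O)OC | starting material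
2 | (4S,5S)-N4,N5-dimethoxy-N4,N5,2,2-tetramethyl-1,3-dioxolane-4,5-dicarboxamide | CC1(C)O[C@H](C(=O)N(C)OC)[C@H](O1)C(=O)N(C)OC | intermediate
3 | (4S,5S)-4,5-diacetyl-2,2-dimethyl-1,3-dioxolane | CC1(C)O[C@H](C(C)=O)[C@H](O1)C(C)=O | intermediate
4 | 1-[(4S,5S)-5-acetyl-2,2-dimethyl-1,3-dioxolan-4-yl]vinyl trifluoromethanesulfonate | CC1(C)O[C@H](C(=C)OS(=O)(=O)C(F)(F)F)[C@H](O1)C(C)=O | intermediate
5 | 1-[(4S,5S)-2,2-dimethyl-5-[1-(trimethylstannyl)vinyl]-1,3-dioxolan-4-yl]ethanone | CC1(C)O[C@H](C(=C)[Sn](C)(C)C)[C@H](O1)C(C)=O | intermediate
6 | hex-5-enoic acid | C=CCCCC(=O)O | starting material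
7 | S-phenyl hex-5-enethioate | C=CCCCC(=O)Sc1ccccc1 | intermediate
8 | methacrolein (2-methylprop-2-enal) | CC(=C)C=O | starting material
9 | S-phenyl (5E)-6-methyl-7-oxohept-5-enethioate | O=C/C(C)=C/CCCC(=O)Sc1ccccc1 | intermediate
10 | (2E)-8-[(4R,5S)-5-acetyl-2,2-dimethyl-1,3-dioxolan-4-yl]-2-methyl-7-oxonona-2,8-dienal (C6 R, C7 S in target numbering) | CC1(C)O[C@H](C(=C)C(=O)CCC/C=C(\C)C=O)[C@H](O1)C(C)=O | intermediate
11 | copper enolate of 10 (C4–OCu, C4=C5 with O cis to C6, C19 now CH3; PPh3 on copper not drawn) | CC1(C)O[C@H](/C(C)=C(\O[Cu])CCC/C=C(\C)C=O)[C@H](O1)C(C)=O | intermediate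
12 | copper aldehyde enolate with ring A closed (C5 and C10 as in 13; C9=C11–OCu, Z; PPh3 on copper not drawn) | CC1(C)O[C@H]([C@@]2(C)C(=O)CCC[C@@H]2/C(C)=C\O[Cu])[C@H](O1)C(C)=O | intermediate
13 | trans-decalin keto aldol: 4-oxo, 5β-CH3, 6β,7α-O-isopropylidene, 8α-OH, 8β-CH3, 9β-CH3, 9α-CHO, 10α-H | CC1(C)O[C@H]2[C@H](O1)[C@](C)(O)[C@](C)(C=O)[C@H]3CCCC(=O)[C@]23C | intermediate
14 | E-vinyl iodide of 13 (9α-CH=CHI, 4-oxo) | CC1(C)O[C@H]2[C@H](O1)[C@](C)(O)[C@](C)(/C=C/I)[C@H]3CCCC(=O)[C@]23C | intermediate
15 | Δ3 enol triflate of 14 (C4–OTf, C3=C4) | CC1(C)O[C@H]2[C@H](O1)[C@](C)(O)[C@](C)(/C=C/I)[C@H]3CCC=C(OS(=O)(=O)C(F)(F)F)[C@]23C | intermediate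
16 | 4-bromofuran-2(5H)-one | O=C1OCC(Br)=C1 | starting material
17 | 4-(tributylstannyl)furan-2(5H)-one | CCCC[Sn](CCCC)(CCCC)C1=CC(=O)OC1 | intermediate
18 | 11E-dienyl butenolide with C4 enol triflate, 6β,7α-acetonide, 8α-OH | CC1(C)O[C@H]2[C@H](O1)[C@](C)(O)[C@](C)(/C=C/C4=CC(=O)OC4)[C@H]3CCC=C(OS(=O)(=O)C(F)(F)F)[C@]23C | intermediate
19 | 6β,7α-O-isopropylidene-8α-hydroxycleroda-3,11E,13-trien-15,16-olide | CC1(C)O[C@H]2[C@H](O1)[C@](C)(O)[C@](C)(/C=C/C4=CC(=O)OC4)[C@H]3CCC=C(C)[C@]23C | intermediate
20 | 6β,7α,8α-trihydroxycleroda-3,11E,13-trien-15,16-olide | O[C@H]1[C@H](O)[C@](C)(O)[C@](C)(/C=C/C2=CC(=O)OC2)[C@H]2CCC=C(C)[C@]12C | intermediate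
21 | 6β,7α-diacetoxy-8α-hydroxycleroda-3,11E,13-trien-15,16-olide | CC(=O)O[C@H]1[C@H](OC(C)=O)[C@](C)(O)[C@](C)(/C=C/C2=CC(=O)OC2)[C@H]2CCC=C(C)[C@]12C | target

**Step count and risks**

Total step count: 15 (steps 5, 6 and 11 prepare the two coupling partners). Longest linear sequence: 12 steps (1–4, 7–10, 12–15).

Steps most likely to fail:

1. Step 8 (proposed new method). What may go wrong: protonation or further reduction of the enolates before the carbon–carbon bonds form; β-elimination of the C6 oxygen from the C4/C5 enolate; addition of C10 to the wrong face of the enolate if copper does not hold O6 (the open, allylic-strain-controlled conformer would lead to the mirror-image ring fusion); poor facial selectivity at C9 in the aldol closure. The fallback uses known reactions in separate operations and sets out from 10. Rhodium-catalysed 1,4-hydrosilylation of the terminal enone with Et3SiH and RhCl(PPh3)3 would give the triethylsilyl enol ether F1 regiospecifically. TiCl4 in CH2Cl2 at −78 °C would exchange silicon for titanium, the trichlorotitanium enolate being chelated by O6, and bring about the intramolecular Mukaiyama–Michael addition to the enal, to give after hydrolysis the monocyclic keto aldehyde F2. An amine-catalysed (pyrrolidinium acetate) intramolecular aldol addition of the aldehyde to the C8 ketone would then close ring B and return the route at 13.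

2. Step 10. What may go wrong: loss of HI or carbenoid formation at the vinyl iodide under the amide base, and sulfonylation or fragmentation at the tertiary alkoxide. The fallback sets out from 13 and introduces the iodide only after ring A is finished. 13 would be silylated (Me3SiOTf, 2,6-lutidine) to the 8-O-trimethylsilyl ether F3. With no vinyl iodide and no free alkoxide present, deprotonation at C3 with lithium 2,2,6,6-tetramethylpiperidide at −78 °C, a base that can neither add to nor reduce the non-enolisable neopentyl aldehyde, and trapping with N-(5-chloropyridin-2-yl)bis(trifluoromethanesulfonyl)imide would give the enol triflate aldehyde F4. Negishi methylation (Me2Zn, PdCl2(dppf)) would give the Δ3-4-methyl aldehyde F5, Takai olefination the E-vinyl iodide F6, and Stille coupling with 17 the silyl ether dienyl butenolide F7. Aqueous acetic acid would remove the silyl ether together with the acetonide and return the route at 20.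

3. Step 9. What may go wrong: slow or incomplete iodo-olefination of the neopentyl aldehyde, retro-aldol opening of ring B promoted by the Lewis-acidic chromium salts, and erosion of the E selectivity. The fallback sets out from 13 and builds the vinyl iodide through an alkyne. Homologation with dimethyl (1-diazo-2-oxopropyl)phosphonate and K2CO3 in methanol at 0 °C (Ohira–Bestmann reaction), a brief exposure to a weak base that should spare the tertiary aldol and the ketone, would give the terminal alkyne F8. Palladium-catalysed hydrostannation (Bu3SnH, PdCl2(PPh3)2), directed to the distal carbon by the quaternary C9, would give the E-vinylstannane F9, and iododestannylation with I2 would return the route at 14.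

**Further compounds**

F1 | step 8 | triethylsilyl enol ether of 10 (C4–OSiEt3, C4=C5) | CC1(C)O[C@H](/C(C)=C(\O[Si](CC)(CC)CC)CCC/C=C(\C)C=O)[C@H](O1)C(C)=O
F2 | step 8 | monocyclic keto aldehyde (ring A closed, C5 and C10 as in 13, C9 epimers) | CC1(C)O[C@H]([C@@]2(C)C(=O)CCC[C@@H]2C(C)C=O)[C@H](O1)C(C)=O
F3 | step 10 | 8-O-trimethylsilyl ether of 13 | CC1(C)O[C@H]2[C@H](O1)[C@](C)(O[Si](C)(C)C)[C@](C)(C=O)[C@H]3CCCC(=O)[C@]23C
F4 | step 10 | Δ3 enol triflate aldehyde (8-O-trimethylsilyl) | CC1(C)O[C@H]2[C@H](O1)[C@](C)(O[Si](C)(C)C)[C@](C)(C=O)[C@H]3CCC=C(OS(=O)(=O)C(F)(F)F)[C@]23C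
F5 | step 10 | Δ3-4-methyl aldehyde (8-O-trimethylsilyl) | CC1(C)O[C@H]2[C@H](O1)[C@](C)(O[Si](C)(C)C)[C@](C)(C=O)[C@H]3CCC=C(C)[C@]23C
F6 | step 10 | E-vinyl iodide (Δ3-4-methyl, 8-O-trimethylsilyl) | CC1(C)O[C@H]2[C@H](O1)[C@](C)(O[Si](C)(C)C)[C@](C)(/C=C/I)[C@H]3CCC=C(C)[C@]23C
F7 | step 10 | 8-O-trimethylsilyl ether of 19 | CC1(C)O[C@H]2[C@H](O1)[C@](C)(O[Si](C)(C)C)[C@](C)(/C=C/C4=CC(=O)OC4)[C@H]3CCC=C(C)[C@]23C
F8 | step 9 | terminal alkyne (9α-ethynyl, 4-oxo, acetonide, 8α-OH) | CC1(C)O[C@H]2[C@H](O1)[C@](C)(O)[C@](C)(C#C)[C@H]3CCCC(=O)[C@]23C
F9 | step 9 | E-vinylstannane (9α-CH=CH–SnBu3, 4-oxo) | CC1(C)O[C@H]2[C@H](O1)[C@](C)(O)[C@](C)(/C=C/[Sn](CCCC)(CCCC)CCCC)[C@H]3CCCC(=O)[C@]23C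
A1 | direct plan | (R)-4,7a-dimethyl-2,3,7,7a-tetrahydro-1H-indene-1,5(6H)-dione | C1CC(=O)C(C)=C2CCC(=O)[C@]12C
A2 | direct plan | trans-hydrindan-8-one with 9α-CH2OH, 9β-CH3 and C3 ethylene ketal | C1CC(=O)[C@](C)(CO)[C@H]2CCC3(OCCO3)[C@]12C
A3 | direct plan | trans-hydrindan-3-one with Δ6 tertiary allylic alcohol and C11 silyl ether | C1=C[C@@](C)(O)[C@](C)(CO[Si](C)(C)C(C)(C)C)[C@H]2CCC(=O)[C@]12C
A4 | direct plan | ring-enlarged decalin enol triflate (3-OTf, Δ3, 4-CH3) | C1=C[C@@](C)(O)[C@](C)(CO[Si](C)(C)C(C)(C)C)[C@H]2CCC(OS(=O)(=O)C(F)(F)F)=C(C)[C@]12C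
A5 | direct plan | 6β,7α-diacetate with C9 vinyl group | CC(=O)O[C@H]1[C@H](OC(C)=O)[C@](C)(O)[C@](C)(C=C)[C@H]2CCC=C(C)[C@]12C
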